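The cis-fused hydroazulene is cut across its seven-membered ring into a three-carbon unit C5–C6–C7 and a four-carbon diene C8=C9–C10=C1 (daucane numbering; C1 is the methyl-bearing ring-fusion carbon), joined beforehand by C2–C3–C4. The feature exploited is the β-hydroxy ketone pattern C4(OH)–C5–C6(O) flanking the ring fusion: an epoxy enolsilane spanning C4–C7 is ionised by a silyl triflate and the resulting silyloxyallyl unit undergoes an intramolecular (4+3) cycloaddition with the tethered (E,E)-diene, forming C1–C5 and C7–C8 and closing both rings in one operation. The epoxide, from a Sharpless epoxidation, relays its configuration to C5, C1 and C8; a later singlet-oxygen ene reaction moves the alkene to C8=C9 and oxygenates C10.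

Key step: step 10

Remarks
- Atom labels C1–C10 follow the daucane skeleton: C1 quaternary ring-fusion carbon (CH3), C2 and C3 the CH2 groups of the five-membered ring, C4 C(OH)(isopropyl), C5 ring-fusion CH, C6 CH(O-aroyl), C7 CH2, C8 C(CH3)=, C9 =CH, C10 CH(O-acyl). Systematic names use azulene numbering.
- The target SMILES is read as (1R,4R,5S,6R,10R) in these labels: cis ring fusion (H5 cis to the C1 methyl), the C4 and C6 oxygens trans to H5, the C10 oxygen cis to the C1 methyl, and an (E)-2-methylbut-2-enoate (tiglate).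
- Assumption: hexa-1,5-diyne, (E)-1-bromoprop-1-ene and 4-[(tert-butyldimethylsilyl)oxy]benzoic acid are bought as catalogue compounds.

Step 1
Reactants: 1 hexa-1,5-diyne (threefold excess); 2 (E)-1-bromoprop-1-ene
Product: 4 (5E,7E)-5-methylnona-5,7-dien-1-yne, via alkenylalane 3 (not isolated)
Conditions: AlMe3, Cp2ZrCl2 (20 mol %), CH2Cl2, 0 °C to rt; then 2, Pd(PPh3)4 (5 mol %), ZnCl2 (cat.), THF, rt
Reagents that add atoms: trimethylaluminium, C[Al](C)C
Why: Negishi zirconium-catalysed methylalumination adds CH3 and Al syn across one terminal alkyne (the excess of diyne should hold it at mono-addition), and the palladium-catalysed cross-coupling of the alkenylalane with the (E)-bromide should proceed with retention on both partners, fixing the (5E,7E)-diene with the methyl cis to the propenyl group.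

Step 2
Reactants: 4 (5E,7E)-5-methylnona-5,7-dien-1-yne
Product: 6 ethyl (6E,8E)-6-methyldeca-6,8-dien-2-ynoate, via lithium acetylide 5 (not isolated)
Conditions: nBuLi, THF, −78 °C; then ClCO2Et, −78 to 0 °C
Reagents that add atoms: ethyl chloroformate, CCOC(=O)Cl
Why: Deprotonation of the terminal alkyne and C-acylation of the acetylide with a chloroformate is a standard ynoate synthesis that leaves the diene untouched.

Step 3
Reactants: 6 ethyl (6E,8E)-6-methyldeca-6,8-dien-2-ynoate
Product: 7 ethyl (2E,6E,8E)-6-methyl-3-(propan-2-yl)deca-2,6,8-trienoate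
Conditions: iPrMgCl, CuI (10 mol %), THF, −78 °C; MeOH quench at −78 °C
Reagents that add atoms: isopropylmagnesium chloride, CC(C)[Mg]Cl
Why: Copper-catalysed conjugate addition of the Grignard reagent to the ynoate is a syn carbometalation, so protonation at low temperature should place hydrogen cis to isopropyl and leave the C3 chain cis to the ester (2E).

Step 4
Reactants: 7 ethyl (2E,6E,8E)-6-methyl-3-(propan-2-yl)deca-2,6,8-trienoate
Product: 8 (2E,6E,8E)-6-methyl-3-(propan-2-yl)deca-2,6,8-trien-1-ol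
Conditions: iBu2AlH, CH2Cl2, −78 °C
Reagents that add atoms: none
Why: 1,2-Reduction of the enoate with diisobutylaluminium hydride should give the allylic alcohol without change of alkene geometry.

Step 5
Reactants: 8 (2E,6E,8E)-6-methyl-3-(propan-2-yl)deca-2,6,8-trien-1-ol
Product: 9 [(2R,3R)-3-[(3E,5E)-3-methylhepta-3,5-dien-1-yl]-3-(propan-2-yl)oxiran-2-yl]methanol
Conditions: Ti(OiPr)4 (10 mol %), D-(−)-diethyl tartrate (12 mol %), tBuOOH, 4 Å molecular sieves, CH2Cl2, −20 °C
Reagents that add atoms: tert-butyl hydroperoxide, CC(C)(C)OO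
Why: Sharpless asymmetric epoxidation is selective for the allylic alkene over the diene, and with the D-(−)-tartrate on this (E)-3,3-disubstituted allylic alcohol (a geraniol-type substrate) oxygen should be delivered to the face that gives the (2R,3R)-epoxide, which sets C4 for good and C5 for later inversion.

Step 6
Reactants: 9 [(2R,3R)-3-[(3E,5E)-3-methylhepta-3,5-dien-1-yl]-3-(propan-2-yl)oxiran-2-yl]methanol
Product: 10 (2S,3R)-3-[(3E,5E)-3-methylhepta-3,5-dien-1-yl]-3-(propan-2-yl)oxirane-2-carbaldehyde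
Conditions: Dess–Martin periodinane, pyridine, CH2Cl2, 0 °C to rt
Reagents that add atoms: none
Why: Buffered Dess–Martin oxidation should give the epoxy aldehyde without opening the epoxide or touching the diene.

Step 7
Reactants: 10 (2S,3R)-3-[(3E,5E)-3-methylhepta-3,5-dien-1-yl]-3-(propan-2-yl)oxirane-2-carbaldehyde
Product: 11 1-[(2R,3R)-3-[(3E,5E)-3-methylhepta-3,5-dien-1-yl]-3-(propan-2-yl)oxiran-2-yl]ethan-1-ol (both carbinol epimers)
Conditions: MeMgBr, THF, −78 °C
Reagents that add atoms: methylmagnesium bromide, C[Mg]Br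
Why: Grignard 1,2-addition to the aldehyde is much faster than epoxide opening at −78 °C, and the carbinol configuration is irrelevant because it is oxidised in the next step.

Step 8
Reactants: 11 1-[(2R,3R)-3-[(3E,5E)-3-methylhepta-3,5-dien-1-yl]-3-(propan-2-yl)oxiran-2-yl]ethan-1-ol
Product: 12 1-[(2S,3R)-3-[(3E,5E)-3-methylhepta-3,5-dien-1-yl]-3-(propan-2-yl)oxiran-2-yl]ethan-1-one
Conditions: Dess–Martin periodinane, pyridine, CH2Cl2, 0 °C to rt
Reagents that add atoms: none
Why: Dess–Martin oxidation of the secondary alcohol should give the epoxy methyl ketone, whose epoxide α-carbon cannot epimerise under these conditions.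

Step 9
Reactants: 12 1-[(2S,3R)-3-[(3E,5E)-3-methylhepta-3,5-dien-1-yl]-3-(propan-2-yl)oxiran-2-yl]ethan-1-one
Product: 13 triethyl({1-[(2S,3R)-3-[(3E,5E)-3-methylhepta-3,5-dien-1-yl]-3-(propan-2-yl)oxiran-2-yl]ethenyl}oxy)silane
Conditions: LiN(SiMe3)2, Et3SiCl, THF, −78 °C (internal quench)
Reagents that add atoms: chlorotriethylsilane, CC[Si](Cl)(CC)CC
Why: Kinetic enolisation can occur only at the methyl group (the other α-carbon is the epoxide carbon), and O-silylation of the lithium enolate should give the epoxy enolsilane that serves as the oxyallyl precursor.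

Step 10
Reactants: 13 triethyl({1-[(2S,3R)-3-[(3E,5E)-3-methylhepta-3,5-dien-1-yl]-3-(propan-2-yl)oxiran-2-yl]ethenyl}oxy)silane
Product: 15 (1R,3aS,6S,8aR)-1-hydroxy-3a,6-dimethyl-1-(propan-2-yl)-2,3,3a,6,7,8a-hexahydroazulen-8(1H)-one, via triethylsilyl ether 14 (not isolated)
Conditions: Et3SiOTf (10 mol %), CH2Cl2, −78 °C; then HF·pyridine, THF, 0 °C
Reagents that add atoms: none
Why: Et3SiOTf silylates the epoxide oxygen, the C5–O bond ionises with help from the enol silane (2-silyloxyallyl cation), the diene terminus C1 bonds to C5 on the face opposite the departing oxygen, C7 then closes on C8 and the oxocarbenium ion at C6 returns its silyl group to the catalyst, so that ketone 14 carries the silyl group on O4 until the fluoride work-up. The closest known reaction type is the silyl-triflate-catalysed intramolecular (4+3) cycloaddition of epoxy enolsilanes with tethered dienes. The five-membered ring closes through C1–C5 as the tether ring of a type 1 intramolecular cycloaddition (attack on the distal epoxide carbon, so the old C4–C5 bond lies in the new ring) and the seven-membered ring closes through C7–C8 in the (4+3) mode, suprafacial on the s-cis diene and on the allyl unit. C4 is untouched, and C5 is set because in the reacting conformer the isopropyl group sits next to H5 and the C4 oxygen next to C6 while the diene comes in anti to that oxygen, which leaves C6 cis to the C4 oxygen on the new cyclopentane. C1 and C8 follow from the compact arrangement of the (E,E)-diene under the W-shaped silyloxyallyl unit: the inside (Z) methyl on C1 then lies under H5, whereas the extended arrangement would push it under C6 and its silyloxy group, so H5 and the C1 methyl should end cis (cis ring fusion) and H8 cis to the C1 methyl. The step needs ring closure at C7–C8 to outrun proton loss from the allyl cation and needs ionisation at C5–O and not at the tertiary C4–O bond; the enol silane held over C8 by the three-atom tether and the allyl-type stabilisation of positive charge at C5 are what secure this.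

Step 11
Reactants: 15 (1R,3aS,6S,8aR)-1-hydroxy-3a,6-dimethyl-1-(propan-2-yl)-2,3,3a,6,7,8a-hexahydroazulen-8(1H)-one
Product: 16 (1R,3aS,6S,8R,8aS)-3a,6-dimethyl-1-(propan-2-yl)-1,2,3,3a,6,7,8,8a-octahydroazulene-1,8-diol
Conditions: Zn(BH4)2, Et2O, −20 °C
Reagents that add atoms: none
Why: In this chelation-controlled reduction of a β-hydroxy ketone, zinc bridges the C4 hydroxyl and the C6 carbonyl and hydride should add from the face of H5 (anti to the C5–C1 bond, the convex face of the cis-fused bicycle), giving the C6 alcohol cis to the C4 hydroxyl.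

Step 12
Reactants: 16 (1R,3aS,6S,8R,8aS)-3a,6-dimethyl-1-(propan-2-yl)-1,2,3,3a,6,7,8,8a-octahydroazulene-1,8-diol; 17 4-[(tert-butyldimethylsilyl)oxy]benzoic acid
Product: 18 (1R,3aS,6S,8R,8aS)-1-hydroxy-3a,6-dimethyl-1-(propan-2-yl)-1,2,3,3a,6,7,8,8a-octahydroazulen-8-yl 4-[(tert-butyldimethylsilyl)oxy]benzoate
Conditions: EDC·HCl, DMAP, CH2Cl2, rt
Reagents that add atoms: none
Why: Steglich esterification should acylate only the secondary C6 hydroxyl, because the tertiary C4 hydroxyl is too hindered to react.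

Step 13
Reactants: 18 (1R,3aS,6S,8R,8aS)-1-hydroxy-3a,6-dimethyl-1-(propan-2-yl)-1,2,3,3a,6,7,8,8a-octahydroazulen-8-yl 4-[(tert-butyldimethylsilyl)oxy]benzoate
Product: 20 (1R,3aR,4R,8R,8aS)-1,4-dihydroxy-3a,6-dimethyl-1-(propan-2-yl)-1,2,3,3a,4,7,8,8a-octahydroazulen-8-yl 4-[(tert-butyldimethylsilyl)oxy]benzoate, via allylic hydroperoxide 19 (not isolated)
Conditions: O2, tetraphenylporphyrin (cat.), visible light, CH2Cl2, 0 °C; then PPh3, 0 °C to rt
Reagents that add atoms: oxygen, O=O
Why: In the Schenck ene reaction singlet oxygen can abstract only the allylic H8 (C1 is quaternary), so oxygen should be delivered suprafacially to C10 on the face of H8 (cis to the C1 methyl) while the alkene moves to C8=C9, and triphenylphosphine then reduces the hydroperoxide to the alcohol.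

Step 14
Reactants: 20 (1R,3aR,4R,8R,8aS)-1,4-dihydroxy-3a,6-dimethyl-1-(propan-2-yl)-1,2,3,3a,4,7,8,8a-octahydroazulen-8-yl 4-[(tert-butyldimethylsilyl)oxy]benzoate; 21 (2E)-2-methylbut-2-enoic acid (tiglic acid)
Product: 23 (1R,3aR,4R,8R,8aS)-1-hydroxy-3a,6-dimethyl-4-{[(2E)-2-methylbut-2-enoyl]oxy}-1-(propan-2-yl)-1,2,3,3a,4,7,8,8a-octahydroazulen-8-yl 4-[(tert-butyldimethylsilyl)oxy]benzoate, via mixed anhydride 22 (not isolated)
Conditions: 21, 2,4,6-trichlorobenzoyl chloride, Et3N, toluene, rt; then 20, DMAP, toluene, 60 °C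
Reagents that add atoms: none
Why: Yamaguchi esterification should acylate the hindered allylic C10 hydroxyl with retention at C10 and without isomerising the (E)-2-methylbut-2-enoate, which is the thermodynamically preferred geometry.

Step 15
Reactants: 23 (1R,3aR,4R,8R,8aS)-1-hydroxy-3a,6-dimethyl-4-{[(2E)-2-methylbut-2-enoyl]oxy}-1-(propan-2-yl)-1,2,3,3a,4,7,8,8a-octahydroazulen-8-yl 4-[(tert-butyldimethylsilyl)oxy]benzoate
Product: 24 (1R,3aR,4R,8R,8aS)-1-hydroxy-3a,6-dimethyl-4-{[(2E)-2-methylbut-2-enoyl]oxy}-1-(propan-2-yl)-1,2,3,3a,4,7,8,8a-octahydroazulen-8-yl 4-hydroxybenzoate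
Conditions: HF·pyridine, pyridine, THF, 0 °C to rt
Reagents that add atoms: none
Why: Fluoride-mediated desilylation should cleave the aryl silyl ether far faster than it affects the two esters, the allylic system or the tertiary alcohol, freeing the phenol of the target.

Compound list
1 | hexa-1,5-diyne | C#CCCC#C | starting material
2 | (E)-1-bromoprop-1-ene | C/C=C/Br | starting material
3 | dimethyl[(1E)-2-methylhex-1-en-5-yn-1-yl]alumane | C#CCC/C(C)=C/[Al](C)C | intermediate
4 | (5E,7E)-5-methylnona-5,7-dien-1-yne | C#CCC/C(C)=C/C=C/C | intermediate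
5 | lithium (5E,7E)-5-methylnona-5,7-dien-1-yn-1-ide | [Li]C#CCC/C(C)=C/C=C/C | intermediate
6 | ethyl (6E,8E)-6-methyldeca-6,8-dien-2-ynoate | CCOC(=O)C#CCC/C(C)=C/C=C/C | intermediate
7 | ethyl (2E,6E,8E)-6-methyl-3-(propan-2-yl)deca-2,6,8-trienoate | CCOC(=O)/C=C(\CC/C(C)=C/C=C/C)C(C)C | intermediate
8 | (2E,6E,8E)-6-methyl-3-(propan-2-yl)deca-2,6,8-trien-1-ol | OC/C=C(\CC/C(C)=C/C=C/C)C(C)C | intermediate
9 | [(2R,3R)-3-[(3E,5E)-3-methylhepta-3,5-dien-1-yl]-3-(propan-2-yl)oxiran-2-yl]methanol | OC[C@H]1O[C@]1(CC/C(C)=C/C=C/C)C(C)C | intermediate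
10 | (2S,3R)-3-[(3E,5E)-3-methylhepta-3,5-dien-1-yl]-3-(propan-2-yl)oxirane-2-carbaldehyde | O=C[C@H]1O[C@]1(CC/C(C)=C/C=C/C)C(C)C | intermediate
11 | 1-[(2R,3R)-3-[(3E,5E)-3-methylhepta-3,5-dien-1-yl]-3-(propan-2-yl)oxiran-2-yl]ethan-1-ol (both carbinol epimers) | CC(O)[C@H]1O[C@]1(CC/C(C)=C/C=C/C)C(C)C | intermediate
12 | 1-[(2S,3R)-3-[(3E,5E)-3-methylhepta-3,5-dien-1-yl]-3-(propan-2-yl)oxiran-2-yl]ethan-1-one | CC(=O)[C@H]1O[C@]1(CC/C(C)=C/C=C/C)C(C)C | intermediate
13 | triethyl({1-[(2S,3R)-3-[(3E,5E)-3-methylhepta-3,5-dien-1-yl]-3-(propan-2-yl)oxiran-2-yl]ethenyl}oxy)silane | C=C(O[Si](CC)(CC)CC)[C@H]1O[C@]1(CC/C(C)=C/C=C/C)C(C)C | intermediate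
14 | (1R,3aS,6S,8aR)-3a,6-dimethyl-1-(propan-2-yl)-1-[(triethylsilyl)oxy]-2,3,3a,6,7,8a-hexahydroazulen-8(1H)-one | C1=C[C@@H](C)CC(=O)[C@@H]2[C@@]1(C)CC[C@@]2(O[Si](CC)(CC)CC)C(C)C | intermediate
15 | (1R,3aS,6S,8aR)-1-hydroxy-3a,6-dimethyl-1-(propan-2-yl)-2,3,3a,6,7,8a-hexahydroazulen-8(1H)-one | C1=C[C@@H](C)CC(=O)[C@@H]2[C@@]1(C)CC[C@@]2(O)C(C)C | intermediate
16 | (1R,3aS,6S,8R,8aS)-3a,6-dimethyl-1-(propan-2-yl)-1,2,3,3a,6,7,8,8a-octahydroazulene-1,8-diol | C1=C[C@@H](C)C[C@@H](O)[C@@H]2[C@@]1(C)CC[C@@]2(O)C(C)C | intermediate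
17 | 4-[(tert-butyldimethylsilyl)oxy]benzoic acid | OC(=O)c1ccc(O[Si](C)(C)C(C)(C)C)cc1 | starting material
18 | (1R,3aS,6S,8R,8aS)-1-hydroxy-3a,6-dimethyl-1-(propan-2-yl)-1,2,3,3a,6,7,8,8a-octahydroazulen-8-yl 4-[(tert-butyldimethylsilyl)oxy]benzoate | C1=C[C@@H](C)C[C@@H](OC(=O)c3ccc(O[Si](C)(C)C(C)(C)C)cc3)[C@@H]2[C@@]1(C)CC[C@@]2(O)C(C)C | intermediate
19 | (1R,3aR,4R,8R,8aS)-4-hydroperoxy-1-hydroxy-3a,6-dimethyl-1-(propan-2-yl)-1,2,3,3a,4,7,8,8a-octahydroazulen-8-yl 4-[(tert-butyldimethylsilyl)oxy]benzoate | OO[C@@H]1C=C(C)C[C@@H](OC(=O)c3ccc(O[Si](C)(C)C(C)(C)C)cc3)[C@@H]2[C@@]1(C)CC[C@@]2(O)C(C)C | intermediate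
20 | (1R,3aR,4R,8R,8aS)-1,4-dihydroxy-3a,6-dimethyl-1-(propan-2-yl)-1,2,3,3a,4,7,8,8a-octahydroazulen-8-yl 4-[(tert-butyldimethylsilyl)oxy]benzoate | O[C@@H]1C=C(C)C[C@@H](OC(=O)c3ccc(O[Si](C)(C)C(C)(C)C)cc3)[C@@H]2[C@@]1(C)CC[C@@]2(O)C(C)C | intermediate
21 | (2E)-2-methylbut-2-enoic acid (tiglic acid) | C/C=C(\C)C(=O)O | starting material
22 | (2E)-2-methylbut-2-enoic 2,4,6-trichlorobenzoic anhydride | C/C=C(\C)C(=O)OC(=O)c1c(Cl)cc(Cl)cc1Cl | intermediate
23 | (1R,3aR,4R,8R,8aS)-1-hydroxy-3a,6-dimethyl-4-{[(2E)-2-methylbut-2-enoyl]oxy}-1-(propan-2-yl)-1,2,3,3a,4,7,8,8a-octahydroazulen-8-yl 4-[(tert-butyldimethylsilyl)oxy]benzoate | C/C=C(\C)C(=O)O[C@@H]1C=C(C)C[C@@H](OC(=O)c3ccc(O[Si](C)(C)C(C)(C)C)cc3)[C@@H]2[C@@]1(C)CC[C@@]2(O)C(C)C | intermediate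
24 | (1R,3aR,4R,8R,8aS)-1-hydroxy-3a,6-dimethyl-4-{[(2E)-2-methylbut-2-enoyl]oxy}-1-(propan-2-yl)-1,2,3,3a,4,7,8,8a-octahydroazulen-8-yl 4-hydroxybenzoate (CNP0273650.8) | C/C=C(\C)C(=O)O[C@@H]1C=C(C)C[C@@H](OC(=O)c2ccc(O)cc2)[C@@H]2[C@@]1(C)CC[C@@]2(O)C(C)C | target

Total step count: 15
Longest linear sequence: 15 steps (1 to 24; compounds 2, 17 and 21 are bought)

Steps most likely to fail

Step 10 (key cycloaddition). What may go wrong: the silylated epoxide may ionise at the tertiary C4–O bond and rearrange by a 1,2-shift. The 1,1-disubstituted diene terminus may also be slow to reach the s-cis geometry, so that the allyl cation loses a proton or is captured at oxygen before the seven-membered ring closes. Partial leakage through the extended arrangement would erode the cis ring fusion. The fallback generates the oxyallyl cation by base from an α-chloro ketone (Föhlisch type), without epoxide activation; it sets out from 12 and returns at 14. Reductive opening of the epoxy ketone 12 with SmI2 (THF/MeOH, −90 °C) should give (4S,7E,9E)-4-hydroxy-7-methyl-4-(propan-2-yl)undeca-7,9-dien-2-one F1. Silylation (Et3SiOTf, 2,6-lutidine, CH2Cl2) should give its triethylsilyl ether, (4S,7E,9E)-7-methyl-4-(propan-2-yl)-4-[(triethylsilyl)oxy]undeca-7,9-dien-2-one F2. Kinetic enolisation at the methyl group and chlorination (LiN(iPr)2, THF, −78 °C, then p-toluenesulfonyl chloride) should give (4S,7E,9E)-1-chloro-7-methyl-4-(propan-2-yl)-4-[(triethylsilyl)oxy]undeca-7,9-dien-2-one F3. NaOCH2CF3 in CF3CH2OH should then form the oxyallyl cation by loss of chloride, and its intramolecular (4+3) cycloaddition should give silyl ether 14, which is desilylated to 15 as in step 10. In this variant C5 rests only on the preference of the isopropyl group to lie trans to C6 on the new ring.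

Step 13 (ene reaction). What may go wrong: singlet oxygen reacts slowly with a 1,2-disubstituted alkene, while the trisubstituted alkene created by the ene reaction is at least as reactive, so over-oxidation and photo-oxidative decomposition may compete. The fallback is epoxidation followed by base-induced isomerisation of the epoxide to the allylic alcohol; it sets out from 18 and returns at 20. mCPBA (NaHCO3, CH2Cl2, 0 °C) should epoxidise C9=C10 on the convex face to give the 4,5-epoxide of 18 (azulene numbering; epoxide oxygen cis to the 3a-methyl group and to H6) F4. Me3SiOTf and DBU (toluene, 0 °C to rt) should open the silylated epoxide with triflate at C9 and eliminate it anti to H8, giving the 1,4-bis(trimethylsilyl) ether of 20 F5. Citric acid in MeOH should remove the trimethylsilyl groups and give 20.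

Step 11 (ketone reduction). What may go wrong: poor facial selectivity of hydride addition, because the isopropyl group on C4 lies on the same face as H5 and may divert the reagent to the other face of the chelate. The fallback sets C6 by SN2 inversion instead of by face selection; it sets out from 15 and returns at 18. Me4NBH(OAc)3 (MeCN/AcOH, −20 °C; Evans–Saksena reduction with intramolecular hydride delivery from the C4 alkoxyborohydride) should give the C6 epimer, (1R,3aS,6S,8S,8aS)-3a,6-dimethyl-1-(propan-2-yl)-1,2,3,3a,6,7,8,8a-octahydroazulene-1,8-diol F6. Mitsunobu esterification with acid 17 (PPh3, diisopropyl azodicarboxylate, toluene, 0 °C to rt) should then give 18 with inversion at C6.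

Further compounds
F1 | step 10 | (4S,7E,9E)-4-hydroxy-7-methyl-4-(propan-2-yl)undeca-7,9-dien-2-one | CC(=O)C[C@@](O)(CC/C(C)=C/C=C/C)C(C)C
F2 | step 10 | (4S,7E,9E)-7-methyl-4-(propan-2-yl)-4-[(triethylsilyl)oxy]undeca-7,9-dien-2-one | CC(=O)C[C@@](O[Si](CC)(CC)CC)(CC/C(C)=C/C=C/C)C(C)C
F3 | step 10 | (4S,7E,9E)-1-chloro-7-methyl-4-(propan-2-yl)-4-[(triethylsilyl)oxy]undeca-7,9-dien-2-one | ClCC(=O)C[C@@](O[Si](CC)(CC)CC)(CC/C(C)=C/C=C/C)C(C)C
F4 | step 13 | 4,5-epoxide of 18 (azulene numbering; epoxide oxygen cis to the 3a-methyl group and to H6) | O1[C@@H]2[C@H]1[C@@H](C)C[C@@H](OC(=O)c3ccc(O[Si](C)(C)C(C)(C)C)cc3)[C@@H]3[C@@]2(C)CC[C@@]3(O)C(C)C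
F5 | step 13 | 1,4-bis(trimethylsilyl) ether of 20 | C[Si](C)(C)O[C@@H]1C=C(C)C[C@@H](OC(=O)c3ccc(O[Si](C)(C)C(C)(C)C)cc3)[C@@H]2[C@@]1(C)CC[C@@]2(O[Si](C)(C)C)C(C)C
F6 | step 11 | (1R,3aS,6S,8S,8aS)-3a,6-dimethyl-1-(propan-2-yl)-1,2,3,3a,6,7,8,8a-octahydroazulene-1,8-diol | C1=C[C@@H](C)C[C@H](O)[C@@H]2[C@@]1(C)CC[C@@]2(O)C(C)C
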